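## Retrosynthetic overview
1. The target comes from its C-7 carbinol (a megaphone-type hydroxy-enone) by benzylic oxidation, so the C-7 configuration never matters.
2. The hydroxy-enone comes from a porosin-type tetrahydrobenzofuran-6-one. 1,2-Reduction and acid-induced 1,3-carbonyl transposition open the furan ring, as presumed for ring-opened 8.1'-neolignans in nature.
3. The porosin-type ketone comes from a burchellin-type cross-conjugated dienone by 1,4-reduction, with C-5 (OMe) set under thermodynamic control.
4. The dienone comes from the only ring-forming event, a dearomative [3+2] of an allylphenol-derived phenoxenium (quinone-monoketal) cation with (Z)-propenylveratrole under a chiral counter-anion. The C8–C1' bond forms first, then C7–O closes the dihydrofuran ring. The six-membered ring is the dearomatised arene.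
5. The cation traces back to 2-allyl-4,5-dimethoxyphenol, made from 3,4-dimethoxyphenol and allyl bromide. The Z-alkene comes from (E)-methyl isoeugenol.

The sense of induction of the chiral acid in step 4 cannot be read from precedent. IDPi (BINOL-derived imidodiphosphorimidate, 3,3'-bis[3,5-bis(trifluoromethyl)phenyl], N-triflyl) is written for the antipode that gives (3S,3aS)-11, to be established on the first run.

## Route

Step 1
Reactants: 1 3,4-dimethoxyphenol; 2 allyl bromide
Product: 4 2-allyl-4,5-dimethoxyphenol, via allyl aryl ether 3 (not isolated)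
Conditions: K2CO3 (1.1 equiv), 2 (1.0 equiv), NMP, 50 °C; filter; filtrate 200 °C, Ar
Reagents that add atoms: allyl bromide, C=CCBr
Why: Williamson O-allylation is followed in the same solution by an aromatic Claisen [3,3] rearrangement, which delivers the allyl group to the less hindered ortho carbon (para to the 3-OMe) and rearomatises, with no stereocentre formed.

Step 2
Reactants: 4 2-allyl-4,5-dimethoxyphenol
Product: 5 2-allyl-4,4,5-trimethoxycyclohexa-2,5-dien-1-one
Conditions: PhI(OAc)2 (1.05 equiv), MeOH, 0 °C
Reagents that add atoms: methanol, CO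
Why: This is a trivalent-iodine oxidative dearomatisation of a 4-methoxyphenol (quinone monoketal synthesis), in which methanol captures the phenoxenium ion at the methoxy-bearing para carbon and the isolated allyl group is untouched, with no stereocentre formed.

Step 3
Reactants: 6 (E)-1,2-dimethoxy-4-(prop-1-en-1-yl)benzene ((E)-methyl isoeugenol)
Product: 7 (Z)-1,2-dimethoxy-4-(prop-1-en-1-yl)benzene
Conditions: fac-Ir(ppy)3 (1 mol %), MeCN, 450 nm LED, rt; AgNO3–SiO2 chromatography
Reagents that add atoms: none
Why: In this photosensitised triplet energy-transfer E→Z isomerisation the twisted Z-styrene has the higher triplet energy and is not re-excited, so it accumulates at the photostationary state and is freed of residual E-isomer on silver-loaded silica.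

Step 4
Reactants: 5 2-allyl-4,4,5-trimethoxycyclohexa-2,5-dien-1-one; 7 (Z)-1,2-dimethoxy-4-(prop-1-en-1-yl)benzene
Product: 11 (2R,3S,3aS)-3a-allyl-2-(3,4-dimethoxyphenyl)-5-methoxy-3-methyl-3,3a-dihydro-1-benzofuran-6(2H)-one, via methoxy-oxocarbenium ion 8 (not isolated), via O-methyl oxonium cycloadduct 9 (not isolated), via C-6 dimethyl ketal 10 (not isolated)
Conditions: IDPi (5 mol %, enantiomer giving 11), 7 (1.3 equiv, slow addition), CH2Cl2, −70 → −30 °C; then H2O–THF, 0 °C; recrystallise to ≥99% ee
Reagents that add atoms: water, O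
Why: Proposed new method: the confined strong acid ionises ketal 5 to the planar cation 8, which stays paired with the chiral IDPi anion so that only one face of the allyl-bearing carbon is open (absolute control of C-3a), the Z-alkene then adds through its CH(CH3) terminus in the aryl-endo, π-stacked orientation that turns the methyl group away from the allyl group (C-3 relative to C-3a), the ring carbonyl oxygen closes suprafacially on the veratryl cation (cis C-2/C-3, a centre erased in step 7), and methanol followed by water releases the proton and the C-6 ketone; the closest known reaction types are the racemic acid-catalysed Büchi-type quinone-monoketal/propenylarene [3+2]–[5+2] cycloaddition and IDPi-catalysed asymmetric additions of aryl olefins to oxocarbenium ions (asymmetric counter-anion-directed catalysis).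

Step 5
Reactants: 11 (2R,3S,3aS)-3a-allyl-2-(3,4-dimethoxyphenyl)-5-methoxy-3-methyl-3,3a-dihydro-1-benzofuran-6(2H)-one
Product: 13 (2R,3S,3aR,5R)-3a-allyl-2-(3,4-dimethoxyphenyl)-5-methoxy-3-methyl-3,3a,4,5-tetrahydro-1-benzofuran-6(2H)-one, via 5-epimeric ketone 12 (not isolated)
Conditions: Cu(OAc)2·H2O (5 mol %), 1,2-(Ph2P)2C6H4 (5 mol %), (EtO)2MeSiH (1.5 equiv), t-BuOH (2 equiv), toluene, 0 °C → rt; then DBU (0.2 equiv), 40 °C
Reagents that add atoms: none
Why: This copper hydride 1,4-reduction (Stryker–Lipshutz type) touches only the α-methoxy enone, because the other C=C is a deactivated vinylogous ester and the allyl group is unactivated, and DBU epimerisation then places the C-5 methoxy group equatorial, trans to the allyl group that the ring fusion locks pseudo-axial, which is the (5R) configuration.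

Step 6
Reactants: 13 (2R,3S,3aR,5R)-3a-allyl-2-(3,4-dimethoxyphenyl)-5-methoxy-3-methyl-3,3a,4,5-tetrahydro-1-benzofuran-6(2H)-one
Product: 15 (4R,6R)-6-allyl-6-[(1R,2S)-1-(3,4-dimethoxyphenyl)-1-hydroxypropan-2-yl]-4-methoxycyclohex-2-en-1-one, via C-6 allylic alcohol 14 (not isolated)
Conditions: DIBAL-H (1.2 equiv), CH2Cl2, −78 °C; then 1 M aq. HCl–THF, 0 °C, 30 min
Reagents that add atoms: water, O
Why: In this Stork–Danheiser-type 1,2-reduction and acid-induced 1,3-carbonyl transposition the allylic alcohol ionises to the O-stabilised allyl cation, water adds at C-7a, and the hemiketal collapses to open the furan ring, which destroys only the new C-6 carbinol centre and leaves C-3, C-3a and C-5 untouched.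

Step 7
Reactants: 15 (4R,6R)-6-allyl-6-[(1R,2S)-1-(3,4-dimethoxyphenyl)-1-hydroxypropan-2-yl]-4-methoxycyclohex-2-en-1-one
Product: 16 (4R,6R)-6-allyl-6-[(2S)-1-(3,4-dimethoxyphenyl)-1-oxopropan-2-yl]-4-methoxycyclohex-2-en-1-one
Conditions: Dess–Martin periodinane (1.2 equiv), CH2Cl2, 0 °C → rt
Reagents that add atoms: none
Why: The Dess–Martin oxidation of the benzylic carbinol runs without base, so the now enolisable C-8 centre is not epimerised, the enone, methyl ether and allyl group are inert, and both C-7 epimers of 15 converge on the same ketone.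

## Compound list
1 | 3,4-dimethoxyphenol | COc1ccc(O)cc1OC | starting material
2 | allyl bromide | C=CCBr | starting material
3 | 4-(allyloxy)-1,2-dimethoxybenzene | C=CCOc1ccc(OC)c(OC)c1 | intermediate
4 | 2-allyl-4,5-dimethoxyphenol | C=CCc1cc(OC)c(OC)cc1O | intermediate
5 | 2-allyl-4,4,5-trimethoxycyclohexa-2,5-dien-1-one | C=CCC1=CC(OC)(OC)C(OC)=CC1=O | intermediate
6 | (E)-1,2-dimethoxy-4-(prop-1-en-1-yl)benzene | C/C=C/c1ccc(OC)c(OC)c1 | starting material
7 | (Z)-1,2-dimethoxy-4-(prop-1-en-1-yl)benzene | C/C=C\c1ccc(OC)c(OC)c1 | intermediate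
8 | 2-allyl-4,5-dimethoxyphenoxenium (4-methoxy-oxocarbenium) ion | C=CCC1=CC(=[O+]C)C(OC)=CC1=O | intermediate
9 | (2R,3S,3aS) O-methyl oxonium form of 11 | C=CC[C@]12C=C(OC)C(=[O+]C)C=C1O[C@@H](c3ccc(OC)c(OC)c3)[C@H]2C | intermediate
10 | (2R,3S,3aS)-3a-allyl-2-(3,4-dimethoxyphenyl)-5,6,6-trimethoxy-3-methyl-2,3,3a,6-tetrahydro-1-benzofuran | C=CC[C@]12C=C(OC)C(OC)(OC)C=C1O[C@@H](c3ccc(OC)c(OC)c3)[C@H]2C | intermediate
11 | (2R,3S,3aS)-3a-allyl-2-(3,4-dimethoxyphenyl)-5-methoxy-3-methyl-3,3a-dihydro-1-benzofuran-6(2H)-one | C=CC[C@]12C=C(OC)C(=O)C=C1O[C@@H](c3ccc(OC)c(OC)c3)[C@H]2C | intermediate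
12 | (2R,3S,3aR,5S)-3a-allyl-2-(3,4-dimethoxyphenyl)-5-methoxy-3-methyl-3,3a,4,5-tetrahydro-1-benzofuran-6(2H)-one | C=CC[C@]12C[C@H](OC)C(=O)C=C1O[C@@H](c3ccc(OC)c(OC)c3)[C@H]2C | intermediate
13 | (2R,3S,3aR,5R)-3a-allyl-2-(3,4-dimethoxyphenyl)-5-methoxy-3-methyl-3,3a,4,5-tetrahydro-1-benzofuran-6(2H)-one | C=CC[C@]12C[C@@H](OC)C(=O)C=C1O[C@@H](c3ccc(OC)c(OC)c3)[C@H]2C | intermediate
14 | (2R,3S,3aR,5R)-3a-allyl-2-(3,4-dimethoxyphenyl)-5-methoxy-3-methyl-2,3,3a,4,5,6-hexahydro-1-benzofuran-6-ol (C-6 epimers, centre lost at once) | C=CC[C@]12C[C@@H](OC)C(O)C=C1O[C@@H](c3ccc(OC)c(OC)c3)[C@H]2C | intermediate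
15 | (4R,6R)-6-allyl-6-[(1R,2S)-1-(3,4-dimethoxyphenyl)-1-hydroxypropan-2-yl]-4-methoxycyclohex-2-en-1-one | C=CC[C@]1([C@H](C)[C@@H](O)c2ccc(OC)c(OC)c2)C[C@@H](OC)C=CC1=O | intermediate
16 | (4R,6R)-6-allyl-6-[(2S)-1-(3,4-dimethoxyphenyl)-1-oxopropan-2-yl]-4-methoxycyclohex-2-en-1-one | C=CC[C@]1([C@H](C)C(=O)c2ccc(OC)c(OC)c2)C[C@@H](OC)C=CC1=O | target

## Step count and risks
Total step count: 7.
Longest linear sequence: 6 (steps 1, 2, 4, 5, 6, 7).

**Risk 1 (step 4).**
- The ion pair may give low ee.
- The strong acid may isomerise or oligomerise the electron-rich Z-alkene.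
- Carbon closure ([5+2]) may compete with oxygen closure.

The fallback sets out from 4 and comes back at 11. It replaces the free cation and chiral anion by a neutral quinone held in a stoichiometric chiral Lewis acid. Oxidative demethylation of 4 (PhI(OAc)2, MeCN–H2O, 0 °C) gives 2-allyl-5-methoxy-1,4-benzoquinone F1. A tetravalent titanium complex made from TiCl4, Ti(OiPr)4 and the TADDOL enantiomer that gives F2 (CH2Cl2–toluene, −78 °C) chelates the C-4 carbonyl and 5-methoxy pair of F1. This activates the allyl-bearing carbon for attack by 7 inside a defined chiral pocket. Oxygen closure and chloride-induced loss of the methyl group give (2R,3S,3aS)-3a-allyl-2-(3,4-dimethoxyphenyl)-5-hydroxy-3-methyl-3,3a-dihydro-1-benzofuran-6(2H)-one F2. O-Methylation of this diosphenol (MeI, K2CO3, acetone) returns to 11.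

**Risk 2 (step 5).**
- The β-carbon is neopentylic and the enone carries a donor, so hydride transfer may be slow.
- 1,2-Reduction may intervene.

The fallback sets out from 11 and comes back at 13. It replaces the nucleophilic metal hydride by biocatalysis. An ene-reductase of the Old Yellow Enzyme family (OPR3 or YqjM type) is used with NADP+, glucose and glucose dehydrogenase in phosphate buffer–MTBE at 30 °C. The enzyme binds the C-6 carbonyl and delivers flavin hydride to C-4 and a tyrosine proton to C-5. Both 4,4-disubstituted cyclohexadienones and 2-methoxy enones are accepted substrate classes, and isolated alkenes are not reduced. The same DBU equilibration then fixes C-5.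

**Risk 3 (step 6).**
- The electron-rich benzylic alcohol and the allyl cation meet aqueous acid, so cyclisation onto the allyl group is possible.
- C-5 could scramble by reversible proton loss.
- Methanol could be eliminated.

The fallback sets out from 13 and comes back at 16, which makes step 7 unnecessary. It opens the ring oxidatively first. DDQ in wet CH2Cl2 abstracts the C-2 benzylic hydride, and hydrolysis of the oxocarbenium ion gives (4R,6R)-4-allyl-4-[(2S)-1-(3,4-dimethoxyphenyl)-1-oxopropan-2-yl]-6-methoxycyclohexane-1,3-dione F3. Sulfonylation at the less hindered enol oxygen (Tf2O, 2,6-lutidine, CH2Cl2, −78 °C) gives (4R,6R)-4-allyl-4-[(2S)-1-(3,4-dimethoxyphenyl)-1-oxopropan-2-yl]-6-methoxy-3-oxocyclohex-1-en-1-yl trifluoromethanesulfonate F4. Palladium-catalysed formate reduction (Pd(OAc)2, PPh3, HCO2H, Bu3N, DMF, 40 °C) replaces the triflate by hydrogen and delivers 16.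

## Further compounds
F1 | step 4 | 2-allyl-5-methoxy-1,4-benzoquinone | C=CCC1=CC(=O)C(OC)=CC1=O
F2 | step 4 | (2R,3S,3aS)-3a-allyl-2-(3,4-dimethoxyphenyl)-5-hydroxy-3-methyl-3,3a-dihydro-1-benzofuran-6(2H)-one | C=CC[C@]12C=C(O)C(=O)C=C1O[C@@H](c3ccc(OC)c(OC)c3)[C@H]2C
F0 | step 5 | none | none
F3 | step 6 | (4R,6R)-4-allyl-4-[(2S)-1-(3,4-dimethoxyphenyl)-1-oxopropan-2-yl]-6-methoxycyclohexane-1,3-dione | C=CC[C@]1([C@H](C)C(=O)c2ccc(OC)c(OC)c2)C[C@@H](OC)C(=O)CC1=O
F4 | step 6 | (4R,6R)-4-allyl-4-[(2S)-1-(3,4-dimethoxyphenyl)-1-oxopropan-2-yl]-6-methoxy-3-oxocyclohex-1-en-1-yl trifluoromethanesulfonate | C=CC[C@]1([C@H](C)C(=O)c2ccc(OC)c(OC)c2)C[C@@H](OC)C(OS(=O)(=O)C(F)(F)F)=CC1=O
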